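**Retrosynthetic overview**

1. The target is two 2,3-cis units joined C4 (upper pyran ring) to C6 (lower ring A). This bond is cut first: Friedel–Crafts alkylation of a lower-unit arene by the C4 benzylic cation of a protected upper flavan-3,4-diol (15).
2. The lower pyran ring is not closed as a six-membered ring. It passes through the coupling as a 2-aryl-2,3-dihydrobenzofuran (O1, C2, C3 and ring-A carbons C4a/C8a in place, the future C4 an exocyclic ester/formyl carbon on C3) and is enlarged afterwards by an α-ketol 1,2-aryl shift (17 → 18). The same shift on the monomer (12 → 13) supplies the upper unit.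
3. Enabling feature: in the lower unit C3 and C4 both carry oxygen, and C4 is bonded to C4a, which is ortho to the O1-bearing C8a and para to the C7 oxygen of ring A. A C3 carbinol bearing a formyl group therefore has a very electron-rich aryl carbon to shift, and the shift gives exactly C3=O/C4–OH.
4. The dihydrofuran ring comes from an enantioselective carbenoid C–H insertion into the O–CH2–aryl ether (sets C2) and an anti enolate hydroxylation (sets the carbinol whose face is relayed to C4). C3 is set last by hydroxyl-directed reduction.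
5. Ring order: rings A and B are bought; dihydrofuran ring (step 6); upper pyran by ring expansion (step 9); interflavan bond (step 12); lower pyran by ring expansion (step 14); reduction and global hydrogenolysis.

Key step: step 14

Assumption: Rh2(R-PTTL)4 is taken to give the (2S) ring of 9 in step 6, by analogy with other 2-aryl-2,3-dihydrobenzofuran-3-carboxylates; if the insertion gives the antipode, Rh2(S-PTTL)4 is used instead.

**Route**

Step 1
Reactants: 1 1-(2,3,4-trihydroxyphenyl)ethan-1-one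
Product: 2 1-[3,4-bis(benzyloxy)-2-hydroxyphenyl]ethan-1-one
Conditions: BnBr (2.1 equiv), K2CO3, acetone, reflux
Reagents that add atoms: benzyl bromide, BrCc1ccccc1
Why: Williamson etherification; the 2-OH is hydrogen-bonded to the acetyl group and is the least reactive, so only O3 and O4 should be benzylated.

Step 2
Reactants: 2 1-[3,4-bis(benzyloxy)-2-hydroxyphenyl]ethan-1-one; 3 1-(benzyloxy)-4-(chloromethyl)benzene
Product: 4 1-[3,4-bis(benzyloxy)-2-{[4-(benzyloxy)phenyl]methoxy}phenyl]ethan-1-one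
Conditions: K2CO3, KI (cat.), DMF, 70 °C
Reagents that add atoms: none
Why: Williamson etherification of the chelated phenol under iodide catalysis; it installs the O–CH2–aryl unit that later becomes O1–C2 with ring B.

Step 3
Reactants: 4 1-[3,4-bis(benzyloxy)-2-{[4-(benzyloxy)phenyl]methoxy}phenyl]ethan-1-one
Product: 6 2-[3,4-bis(benzyloxy)-2-{[4-(benzyloxy)phenyl]methoxy}phenyl]acetic acid, via thiomorpholide 5 (not isolated)
Conditions: S8, morpholine, 130 °C; then KOH, EtOH/H2O, reflux; dilute HCl, 0 °C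
Reagents that add atoms: water, O (as aqueous KOH, both carboxyl oxygens of 6); sulfur, S1SSSSSSS1, and morpholine, C1COCCN1 (atoms kept only in intermediate 5)
Why: Willgerodt–Kindler reaction moves the oxidised carbon to the chain end and the thioamide is hydrolysed in the same flask; the basic medium spares the acid-labile 4-(benzyloxy)benzyl aryl ether.

Step 4
Reactants: 6 2-[3,4-bis(benzyloxy)-2-{[4-(benzyloxy)phenyl]methoxy}phenyl]acetic acid
Product: 7 methyl 2-[3,4-bis(benzyloxy)-2-{[4-(benzyloxy)phenyl]methoxy}phenyl]acetate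
Conditions: MeI, K2CO3, DMF, rt
Reagents that add atoms: iodomethane, CI
Why: SN2 O-alkylation of the carboxylate.

Step 5
Reactants: 7 methyl 2-[3,4-bis(benzyloxy)-2-{[4-(benzyloxy)phenyl]methoxy}phenyl]acetate
Product: 8 methyl 2-diazo-2-[3,4-bis(benzyloxy)-2-{[4-(benzyloxy)phenyl]methoxy}phenyl]acetate
Conditions: 4-acetamidobenzenesulfonyl azide, DBU, MeCN, 0 °C to rt
Reagents that add atoms: 4-acetamidobenzenesulfonyl azide, CC(=O)Nc1ccc(cc1)S(=O)(=O)N=[N+]=[N-]
Why: Regitz diazo transfer to an arylacetate, the standard entry to aryldiazoacetates.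

Step 6
Reactants: 8 methyl 2-diazo-2-[3,4-bis(benzyloxy)-2-{[4-(benzyloxy)phenyl]methoxy}phenyl]acetate
Product: 9 methyl (2S,3R)-6,7-bis(benzyloxy)-2-[4-(benzyloxy)phenyl]-2,3-dihydro-1-benzofuran-3-carboxylate (cis)
Conditions: dirhodium tetrakis[N-phthaloyl-(R)-tert-leucinate], Rh2(R-PTTL)4 (1 mol%), toluene, −60 °C
Reagents that add atoms: none
Why: intramolecular rhodium carbenoid 1,5 C–H insertion into the ether-activated benzylic C–H closes the dihydrofuran ring; the chiral carboxylate catalyst sets C2, and the cis/trans ratio at C3 does not matter because C3 is planarised in step 7.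

Step 7
Reactants: 9 methyl (2S,3R)-6,7-bis(benzyloxy)-2-[4-(benzyloxy)phenyl]-2,3-dihydro-1-benzofuran-3-carboxylate
Product: 11 methyl (2R,3S)-6,7-bis(benzyloxy)-2-[4-(benzyloxy)phenyl]-3-hydroxy-2,3-dihydro-1-benzofuran-3-carboxylate, via potassium enolate 10 (not isolated)
Conditions: KN(SiMe3)2, THF, −78 °C; then 2-(benzenesulfonyl)-3-phenyloxaziridine, −78 °C; aq. NH4Cl
Reagents that add atoms: 2-(benzenesulfonyl)-3-phenyloxaziridine, O=S(=O)(N1OC1c1ccccc1)c1ccccc1 (the 3-OH oxygen); KN(SiMe3)2, C[Si](C)(C)[N-][Si](C)(C)C.[K+] (potassium kept only in intermediate 10)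
Why: ester enolate hydroxylation by an N-sulfonyloxaziridine; the oxidant should approach the planar enolate anti to the C2 aryl group, so the 3-OH ends trans to the aryl group and both C3 epimers of 9 converge.

Step 8
Reactants: 11 methyl (2R,3S)-6,7-bis(benzyloxy)-2-[4-(benzyloxy)phenyl]-3-hydroxy-2,3-dihydro-1-benzofuran-3-carboxylate
Product: 12 (2R,3S)-6,7-bis(benzyloxy)-2-[4-(benzyloxy)phenyl]-3-hydroxy-2,3-dihydro-1-benzofuran-3-carbaldehyde
Conditions: i-Bu2AlH (2.5 equiv), CH2Cl2, −78 °C; aq. potassium sodium tartrate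
Reagents that add atoms: none
Why: partial reduction of an α-hydroxy ester to the aldehyde; the aluminium hemiacetal is held by chelation to the neighbouring aluminium alkoxide at −78 °C.

Step 9
Reactants: 12 (2R,3S)-6,7-bis(benzyloxy)-2-[4-(benzyloxy)phenyl]-3-hydroxy-2,3-dihydro-1-benzofuran-3-carbaldehyde
Product: 13 (2R,4S)-7,8-bis(benzyloxy)-2-[4-(benzyloxy)phenyl]-4-hydroxychroman-3-one (2,4-trans)
Conditions: Me2AlCl (1.2 equiv), CH2Cl2, −78 to −20 °C; aq. potassium sodium tartrate, 0 °C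
Reagents that add atoms: none
Why: α-ketol (acyloin) rearrangement with ring enlargement, the monomer version of step 14; the aluminium chelate relays the face of the C3–OH to the new C4–OH, which ends trans to the 2-aryl group.

Step 10
Reactants: 13 (2R,4S)-7,8-bis(benzyloxy)-2-[4-(benzyloxy)phenyl]-4-hydroxychroman-3-one
Product: 14 (2R,3R,4S)-7,8-bis(benzyloxy)-2-[4-(benzyloxy)phenyl]chromane-3,4-diol (2,3-cis-3,4-trans)
Conditions: Me4NBH(OAc)3, MeCN/AcOH (1:1), −30 °C
Reagents that add atoms: none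
Why: hydroxyl-directed triacetoxyborohydride reduction (Saksena–Evans type); hydride is delivered from boron bound to O4 on the face of the 4-OH, so the 3-OH should end trans to the 4-OH and cis to the 2-aryl group.

Step 11
Reactants: 14 (2R,3R,4S)-7,8-bis(benzyloxy)-2-[4-(benzyloxy)phenyl]chromane-3,4-diol
Product: 15 (2R,3R,4S)-3,4,7,8-tetrakis(benzyloxy)-2-[4-(benzyloxy)phenyl]chromane
Conditions: NaH, BnBr, Bu4NI (cat.), DMF, 0 °C to rt
Reagents that add atoms: benzyl bromide, BrCc1ccccc1
Why: Williamson etherification; the 4-benzyloxy group is the later leaving group and the 3-benzyl ether is removed with the others at the end.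

Step 12
Reactants: 15 (2R,3R,4S)-3,4,7,8-tetrakis(benzyloxy)-2-[4-(benzyloxy)phenyl]chromane; 11 methyl (2R,3S)-6,7-bis(benzyloxy)-2-[4-(benzyloxy)phenyl]-3-hydroxy-2,3-dihydro-1-benzofuran-3-carboxylate
Product: 16 methyl (2R,3S)-6,7-bis(benzyloxy)-2-[4-(benzyloxy)phenyl]-3-hydroxy-5-{(2R,3R)-3,7,8-tris(benzyloxy)-2-[4-(benzyloxy)phenyl]chroman-4-yl}-2,3-dihydro-1-benzofuran-3-carboxylate (new C4–aryl bond trans to the 3-benzyloxy group)
Conditions: TMSOTf (0.1 equiv), 11 (3 equiv, excess recovered), 4 Å molecular sieves, CH2Cl2, −78 to −40 °C; Et3N quench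
Reagents that add atoms: none
Why: ionisation of the 4-benzyloxy group gives the C4 benzylic cation (stabilised by O1 and O7), which undergoes Friedel–Crafts alkylation at C5 of 11 (para to O1, ortho to the 6-benzyloxy group; C4 is shielded by the quaternary C3); attack anti to the axial 3-benzyloxy group sets the 3,4-trans bond, and 11 has no ionisable benzylic C–O of its own.

Step 13
Reactants: 16 dimer methyl ester
Product: 17 the 3-carbaldehyde corresponding to 16 (all stereocentres as in 16)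
Conditions: i-Bu2AlH (2.5 equiv), CH2Cl2, −78 °C; aq. potassium sodium tartrate
Reagents that add atoms: none
Why: partial reduction of the α-hydroxy ester as in step 8; the benzyl ethers and the interflavan bond are inert to the hydride.

Step 14
Reactants: 17 dimer hydroxy aldehyde
Product: 18 (2R,4S)-7,8-bis(benzyloxy)-2-[4-(benzyloxy)phenyl]-4-hydroxy-6-{(2R,3R)-3,7,8-tris(benzyloxy)-2-[4-(benzyloxy)phenyl]chroman-4-yl}chroman-3-one (4-OH trans to the 2-aryl group)
Conditions: Me2AlCl (1.2 equiv), CH2Cl2, −78 to −20 °C; aq. potassium sodium tartrate, 0 °C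
Reagents that add atoms: none
Why: The tertiary hydroxyl is converted by Me2AlCl into an aluminium alkoxide that also binds the formyl oxygen, and in this five-membered chelate the ring-A carbon C3a (ortho to O1, para to the 6-benzyloxy group) shifts with its bonding pair from C3 to the formyl carbon while C3 becomes the ketone: an α-ketol (acyloin) rearrangement with ring enlargement. The closest known reaction type is the Lewis-acid α-ketol rearrangement of tertiary α-hydroxy aldehydes, including 1-hydroxycycloalkanecarbaldehydes that give 2-hydroxycycloalkanones. The pyran ring is closed by this 1,2-shift (the formyl carbon is inserted between C3 and the ring-A carbon), not by a cyclisation, so no endo or exo mode applies. The new stereocentre C4 is set by the chelate: C–O and C=O are held syn-periplanar, the aryl carbon reaches the formyl carbon from its own side of the chelate plane, and the C4–OH therefore takes the ring face of the former C3–OH, trans to the 2-aryl group; C2 is not touched. The step needs aryl migration instead of C2 migration (which would give a 3-hydroxychroman-4-one) and no enolisation of the product: the first is secured by the doubly oxygen-activated migrating carbon, the second by the low temperature and the absence of base. The benzyl ethers and the interflavan bond have already met a stronger Lewis acid in step 12.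

Step 15
Reactants: 18 dimer hydroxy ketone
Product: 19 hepta-O-benzyl ether of 20 (free lower 3-OH and 4-OH; lower unit 2,3-cis-3,4-trans)
Conditions: Me4NBH(OAc)3, MeCN/AcOH (1:1), −30 °C
Reagents that add atoms: none
Why: hydroxyl-directed reduction as in step 10; hydride delivery from the O4-bound boron should set the lower 3-OH trans to the 4-OH and cis to the 2-aryl group.

Step 16
Reactants: 19 hepta-O-benzyl ether of 20
Product: 20 (2R,3R,4S)-6-[(2R,3R,4S)-3,7,8-trihydroxy-2-(4-hydroxyphenyl)chroman-4-yl]-2-(4-hydroxyphenyl)chromane-3,4,7,8-tetrol (target; both units 2,3-cis-3,4-trans)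
Conditions: H2 (1 atm), Pd(OH)2/C, NaHCO3 (solid), THF/MeOH, rt
Reagents that add atoms: none
Why: catalytic hydrogenolysis of the seven benzyl ethers under neutral, buffered conditions; no stereocentre is touched.

**Compound list**

1 | 1-(2,3,4-trihydroxyphenyl)ethan-1-one (gallacetophenone) | CC(=O)c1ccc(O)c(O)c1O | starting material
2 | 1-[3,4-bis(benzyloxy)-2-hydroxyphenyl]ethan-1-one | CC(=O)c1ccc(OCc2ccccc2)c(OCc2ccccc2)c1O | intermediate
3 | 1-(benzyloxy)-4-(chloromethyl)benzene | ClCc1ccc(OCc2ccccc2)cc1 | starting material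
4 | 1-[3,4-bis(benzyloxy)-2-{[4-(benzyloxy)phenyl]methoxy}phenyl]ethan-1-one | CC(=O)c1ccc(OCc2ccccc2)c(OCc2ccccc2)c1OCc1ccc(OCc2ccccc2)cc1 | intermediate
5 | 2-[3,4-bis(benzyloxy)-2-{[4-(benzyloxy)phenyl]methoxy}phenyl]-1-(morpholin-4-yl)ethane-1-thione | S=C(Cc1ccc(OCc2ccccc2)c(OCc2ccccc2)c1OCc1ccc(OCc2ccccc2)cc1)N1CCOCC1 | intermediate
6 | 2-[3,4-bis(benzyloxy)-2-{[4-(benzyloxy)phenyl]methoxy}phenyl]acetic acid | OC(=O)Cc1ccc(OCc2ccccc2)c(OCc2ccccc2)c1OCc1ccc(OCc2ccccc2)cc1 | intermediate
7 | methyl 2-[3,4-bis(benzyloxy)-2-{[4-(benzyloxy)phenyl]methoxy}phenyl]acetate | COC(=O)Cc1ccc(OCc2ccccc2)c(OCc2ccccc2)c1OCc1ccc(OCc2ccccc2)cc1 | intermediate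
8 | methyl 2-diazo-2-[3,4-bis(benzyloxy)-2-{[4-(benzyloxy)phenyl]methoxy}phenyl]acetate | COC(=O)C(=[N+]=[N-])c1ccc(OCc2ccccc2)c(OCc2ccccc2)c1OCc1ccc(OCc2ccccc2)cc1 | intermediate
9 | methyl (2S,3R)-6,7-bis(benzyloxy)-2-[4-(benzyloxy)phenyl]-2,3-dihydro-1-benzofuran-3-carboxylate (cis) | COC(=O)[C@H]1[C@@H](c2ccc(OCc3ccccc3)cc2)Oc2c1ccc(OCc1ccccc1)c2OCc1ccccc1 | intermediate
10 | potassium enolate of 9 (C3 planar, enolate geometry not defined, C2 as in 9) | [K+].[O-]C(OC)=C1c2ccc(OCc3ccccc3)c(OCc3ccccc3)c2O[C@@H]1c1ccc(OCc2ccccc2)cc1 | intermediate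
11 | methyl (2R,3S)-6,7-bis(benzyloxy)-2-[4-(benzyloxy)phenyl]-3-hydroxy-2,3-dihydro-1-benzofuran-3-carboxylate (3-OH trans to 2-aryl) | COC(=O)[C@@]1(O)[C@@H](c2ccc(OCc3ccccc3)cc2)Oc2c1ccc(OCc1ccccc1)c2OCc1ccccc1 | intermediate
12 | (2R,3S)-6,7-bis(benzyloxy)-2-[4-(benzyloxy)phenyl]-3-hydroxy-2,3-dihydro-1-benzofuran-3-carbaldehyde | O=C[C@@]1(O)[C@@H](c2ccc(OCc3ccccc3)cc2)Oc2c1ccc(OCc1ccccc1)c2OCc1ccccc1 | intermediate
13 | (2R,4S)-7,8-bis(benzyloxy)-2-[4-(benzyloxy)phenyl]-4-hydroxychroman-3-one | O=C1[C@@H](O)c2ccc(OCc3ccccc3)c(OCc3ccccc3)c2O[C@@H]1c1ccc(OCc2ccccc2)cc1 | intermediate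
14 | (2R,3R,4S)-7,8-bis(benzyloxy)-2-[4-(benzyloxy)phenyl]chromane-3,4-diol | c1cc2c(c(OCc3ccccc3)c1OCc1ccccc1)O[C@H](c1ccc(OCc3ccccc3)cc1)[C@H](O)[C@H]2O | intermediate
15 | (2R,3R,4S)-3,4,7,8-tetrakis(benzyloxy)-2-[4-(benzyloxy)phenyl]chromane | c1cc2c(c(OCc3ccccc3)c1OCc1ccccc1)O[C@H](c1ccc(OCc3ccccc3)cc1)[C@H](OCc1ccccc1)[C@H]2OCc1ccccc1 | intermediate
16 | dimer methyl ester: 11 bearing at C5 the (2R,3R)-3,7,8-tris(benzyloxy)-2-[4-(benzyloxy)phenyl]chroman-4-yl group, C4–aryl bond trans to the 3-benzyloxy group | C(c5ccccc5)Oc1ccc([C@H]2Oc3c(ccc(OCc5ccccc5)c3OCc5ccccc5)[C@H](c3cc4c(c(OCc5ccccc5)c3OCc5ccccc5)O[C@H](c3ccc(OCc5ccccc5)cc3)[C@]4(O)C(=O)OC)[C@H]2OCc2ccccc2)cc1 | intermediate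
17 | dimer hydroxy aldehyde: 3-carbaldehyde corresponding to 16 | C(c5ccccc5)Oc1ccc([C@H]2Oc3c(ccc(OCc5ccccc5)c3OCc5ccccc5)[C@H](c3cc4c(c(OCc5ccccc5)c3OCc5ccccc5)O[C@H](c3ccc(OCc5ccccc5)cc3)[C@]4(O)C=O)[C@H]2OCc2ccccc2)cc1 | intermediate
18 | dimer hydroxy ketone: (2R,4S)-4-hydroxychroman-3-one lower unit (as 13) bearing the upper chroman-4-yl group at C6 | C(c5ccccc5)Oc1ccc([C@H]2Oc3c(ccc(OCc5ccccc5)c3OCc5ccccc5)[C@H](c3cc4c(c(OCc5ccccc5)c3OCc5ccccc5)O[C@H](c3ccc(OCc5ccccc5)cc3)C(=O)[C@H]4O)[C@H]2OCc2ccccc2)cc1 | intermediate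
19 | hepta-O-benzyl ether of 20 (upper O3, O7, O8, O4'; lower O7, O8, O4' benzylated) | C(c5ccccc5)Oc1ccc([C@H]2Oc3c(ccc(OCc5ccccc5)c3OCc5ccccc5)[C@H](c3cc4c(c(OCc5ccccc5)c3OCc5ccccc5)O[C@H](c3ccc(OCc5ccccc5)cc3)[C@H](O)[C@H]4O)[C@H]2OCc2ccccc2)cc1 | intermediate
20 | (2R,3R,4S)-6-[(2R,3R,4S)-3,7,8-trihydroxy-2-(4-hydroxyphenyl)chroman-4-yl]-2-(4-hydroxyphenyl)chromane-3,4,7,8-tetrol | Oc1ccc([C@H]2Oc3c(ccc(O)c3O)[C@H](c3cc4c(c(O)c3O)O[C@H](c3ccc(O)cc3)[C@H](O)[C@H]4O)[C@H]2O)cc1 | target

**Step count and risks**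

Total step count: 16. Longest linear sequence: 16 steps (1 → 20; compound 11 re-enters the same line in step 12).

Steps most likely to fail:

1. Step 14 (and its monomer model, step 9). C2 may migrate in place of the ring-A carbon, the product ketone may enolise under the Lewis acid (loss of configuration at C4 or C2, drift to the conjugated aryl ketone), or turnover may be slow on the crowded dimer. The fallback sets out from 11 and uses known chemistry only. LiAlH4 in THF at 0 °C should reduce the ester to (2R,3R)-6,7-bis(benzyloxy)-2-[4-(benzyloxy)phenyl]-3-(hydroxymethyl)-2,3-dihydro-1-benzofuran-3-ol F1. TsCl in pyridine should sulfonylate only the primary hydroxyl to give the tosylate F2. Et3Al in CH2Cl2 (−78 to 0 °C) should then promote the pinacol-type 1,2-aryl shift with loss of tosylate, a ring enlargement known for 2-hydroxy sulfonates, to give (2R)-7,8-bis(benzyloxy)-2-[4-(benzyloxy)phenyl]chroman-3-one F3. LiBH(s-Bu)3 in THF at −78 °C should reduce F3 from the face opposite the 2-aryl group to the 2,3-cis flavan-3-ol F4. F4 (3 equiv) is coupled with 15 as in step 12 to give the 4-deoxy dimer F5. DDQ in CH2Cl2/H2O then oxidises the lower C4 methylene, water adding trans to the 3-hydroxyl, and the fallback comes back to the route at 19. For the upper unit the same DDQ oxidation of F4 gives 14.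

2. Step 12. The electrophile may self-condense (its ring A is as nucleophilic as that of 11), O-alkylation may compete, and conversion may be incomplete because a 1,2,3-trioxygenated ring is only a moderate nucleophile. The fallback sets out from 15. NBS in CH2Cl2 at −20 °C should brominate C6 of ring A (para to O1), capping the only nucleophilic position, to give the 6-bromo electrophile F6. Coupling of F6 with 11 under TMSOTf should give the bromo dimer F7. Bu3SnH/AIBN in toluene at 80 °C removes the bromine, and the fallback comes back at 16.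

3. Step 16. Once O7 is unmasked, the lower C4–O bond is of the 4-hydroxybenzyl alcohol type and may be hydrogenolysed, or the carbinol may ionise and give oligomers. The fallback sets out from 18 and changes the order of events. H2 with Pd(OH)2/C in EtOAc/MeOH removes the seven benzyl ethers while the 4-carbinol is still flanked by the C3 ketone, and so is not activated, giving the heptaphenol hydroxy ketone F8. Me4NBH(OAc)3 in MeCN/AcOH at −30 °C then performs the directed reduction, and the fallback comes back at 20.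

**Further compounds**

F1 | step 14 | (2R,3R)-6,7-bis(benzyloxy)-2-[4-(benzyloxy)phenyl]-3-(hydroxymethyl)-2,3-dihydro-1-benzofuran-3-ol | OC[C@@]1(O)[C@@H](c2ccc(OCc3ccccc3)cc2)Oc2c1ccc(OCc1ccccc1)c2OCc1ccccc1
F2 | step 14 | [(2R,3R)-6,7-bis(benzyloxy)-2-[4-(benzyloxy)phenyl]-3-hydroxy-2,3-dihydro-1-benzofuran-3-yl]methyl 4-methylbenzenesulfonate | Cc1ccc(cc1)S(=O)(=O)OC[C@@]1(O)[C@@H](c2ccc(OCc3ccccc3)cc2)Oc2c1ccc(OCc1ccccc1)c2OCc1ccccc1
F3 | step 14 | (2R)-7,8-bis(benzyloxy)-2-[4-(benzyloxy)phenyl]chroman-3-one | O=C1Cc2ccc(OCc3ccccc3)c(OCc3ccccc3)c2O[C@@H]1c1ccc(OCc2ccccc2)cc1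
F4 | step 14 | (2R,3R)-7,8-bis(benzyloxy)-2-[4-(benzyloxy)phenyl]chroman-3-ol | O[C@@H]1Cc2ccc(OCc3ccccc3)c(OCc3ccccc3)c2O[C@@H]1c1ccc(OCc2ccccc2)cc1
F5 | step 14 | 4-deoxy analogue of 19 (lower C4 is CH2) | C(c5ccccc5)Oc1ccc([C@H]2Oc3c(ccc(OCc5ccccc5)c3OCc5ccccc5)[C@H](c3cc4c(c(OCc5ccccc5)c3OCc5ccccc5)O[C@H](c3ccc(OCc5ccccc5)cc3)[C@H](O)C4)[C@H]2OCc2ccccc2)cc1
F6 | step 12 | (2R,3R,4S)-3,4,7,8-tetrakis(benzyloxy)-2-[4-(benzyloxy)phenyl]-6-bromochromane | Brc1cc2c(c(OCc3ccccc3)c1OCc1ccccc1)O[C@H](c1ccc(OCc3ccccc3)cc1)[C@H](OCc1ccccc1)[C@H]2OCc1ccccc1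
F7 | step 12 | 6-bromo analogue of 16 (bromine on C6 of the upper ring A) | C(c5ccccc5)Oc1ccc([C@H]2Oc3c(cc(Br)c(OCc5ccccc5)c3OCc5ccccc5)[C@H](c3cc4c(c(OCc5ccccc5)c3OCc5ccccc5)O[C@H](c3ccc(OCc5ccccc5)cc3)[C@]4(O)C(=O)OC)[C@H]2OCc2ccccc2)cc1
F8 | step 16 | heptaphenol hydroxy ketone (18 without its seven benzyl groups) | Oc1ccc([C@H]2Oc3c(ccc(O)c3O)[C@H](c3cc4c(c(O)c3O)O[C@H](c3ccc(O)cc3)C(=O)[C@H]4O)[C@H]2O)cc1
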